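Our first figure is a leftover: with 1.10 equiv of second substrate, 9.09% of its charge stays behind once the starting material has reacted to the end. Starting material is therefore the limiting reagent, and a flask that stops early leaves some of both. The three flasks differ in their temperature.

in all of them: starting material 0.050 M; second substrate 1.10 equiv; free enzyme 0.1 mol%; time 15 min
- green: temperature 35 °C
- ochre: temperature 20 °C
- teal: at 35 °C until 5.0 min, from then on at 20 °C

1. the flask with the highest amount of target, in percent of the starting material charged ("all alike" if they lie within 1.5 percentage points) (green / ochre / teal / all alike)
2. final target, as a percentage of the starting material charged, in green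
3. final target, as a percentage of the starting material charged, in ochre
4. final target, as a percentage of the starting material charged, in teal

- for target the crystals are counted in
- as a solid, counted per litre of solution: crystals
- the constants hold at 20 °C; other temperatures follow from the activation energies and enthalpies

    crystals ⇌ target, rate k1*(cs1 - [target]) while solid is left; crystals form when [target] > cs1 (cs1 = 38 mM, k1 = 0.11 s⁻¹)
    ternary complex → free enzyme + target (k2 = 200 s⁻¹, Ea2 = 49.0 kJ mol⁻¹)
    free enzyme → unfolded enzyme (k3 = 0.0014 s⁻¹, Ea3 = 279 kJ mol⁻¹)
    second substrate + starting complex ⇌ ternary complex (K4 = 190 L mol⁻¹, k4 = 37000 L mol⁻¹ s⁻¹, Ea4 = 9.00 kJ mol⁻¹, ΔH4 = −60.0 kJ mol⁻¹)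
    starting material + free enzyme ⇌ starting complex (K5 = 6.4 L mol⁻¹, k5 = 53000 L mol⁻¹ s⁻¹, Ea5 = 33.0 kJ mol⁻¹, ΔH5 = −8.00 kJ mol⁻¹)
    ternary complex → spent catalyst (k6 = 0.0093 s⁻¹, Ea6 = 91.0 kJ mol⁻¹)
    (constants at 20 °C)

Free enzyme binds starting material to give the starting complex, which binds second substrate to give the ternary complex. That complex releases target and free enzyme: one round. Free enzyme can unfold and ternary complex can become spent catalyst, and neither returns. Target does not re-enter the round, so crystals play no part in our reckoning.

At 0.1 mol%, each enzyme must make 1000 rounds. How many can it make? Let a and b be the starting material and second substrate left, as fractions of the starting material charged. Balancing the two complexes gives r = ab/(P + Qb) ternary complexes per free enzyme. P is the sum of the inverse binding constant of second substrate and release constant over its binding rate constant, divided by the binding constant of starting material and the squared charge. Q is release constant over the binding rate constant of starting material, divided by the charge. P is 0.667 and Q 0.0755 at 20 °C. The enzyme then makes N rounds: release constant times r, over unfolding constant plus spending constant times r. We replace the falling a and b by their means.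

In ochre, a full run has mean a = 0.5, so r is 0.421 and N is 15800. Loading times N is 15.8 charges, far more than the one charge in the flask. At that mean the rounds take about 18.6 s, far shorter than 15 min. So ochre should run to the end of its starting material.

At 35 °C, release rises to 532 s⁻¹, but unfolding rises to 0.368 s⁻¹ and spending to 0.0572 s⁻¹, while P becomes 2.16 and Q 0.104. With fresh a and b, N is 650, which is 65.0% of the charge, and N falls as a and b fall. Taking the mean conversion as a quarter gives 39.3%. Taking half of that as the mean gives 44.4%. We commit to the middle, 41.8%: the reach, loading times N, the fraction of the charge the enzyme turns over before it is lost.

Teal matches green until 5.0 min. A hot enzyme in a fresh flask lasts about 4.40 s, far shorter than that wait, so we give teal the same reach.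

The forecast named ochre, with 41% in green, 100% in ochre and 41% in teal, saying that “teal's later cooling comes too late to matter”. Our figure for green and teal is 41.8%.

The simulation gives 41.1% in green, >99.9% in ochre and 41.1% in teal, so ochre stands highest.

Green's 41.1% is 411 rounds per enzyme charged, against 418 from our reach of 41.8%. Now take a neighbouring flask: teal with 0.025 mol% of free enzyme, a quarter of the loading. Its fresh reach is 16.2%. Using half of that as the mean conversion gives a reach of 14.0%. That flask ended with 14.2% target and 86% of its starting material still unbound.

(The rate constants come from no measurement; the rest is arithmetic.)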